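## Structural features

The target is a (2S)-flavanone: ring C is a 2,3-dihydro-4H-pyran-4-one (O1, C2, C3, C4, C4a, C8a) fused to the phloroglucinol-type ring A (5-OH, 7-OH, prenyl on C6 between them) and joined through the C2–C1' bond to the resorcinol-type ring B (2'-OH, 4'-OH, prenyl on C5'). C2 is the only stereocentre (S, with O1 > C1' > C3 > H); it is benzylic to a very electron-rich arene, bears O1 and lies β to the C4 ketone, so it has no neighbouring centre to relay from and can be lost by retro-oxa-Michael opening in base or by ionisation of C2–O1 in acid. Ring opening gives a chalcone whose acyl-bearing ring has two ortho hydroxyls, so reclosure can also move the prenyl group from C6 to C8; stereochemistry and regiochemistry therefore stand or fall together. Each prenyl group sits ortho to a phenol, which rules out strong acid (chroman formation) and hydrogenation, and the 5-OH is chelated to the C4 carbonyl. The real difficulty is to create C2 in the S configuration and fix the prenyl group at C6 under conditions that never open ring C, and then to free four phenols without strong acid or base. The key step exploits the fact that C2 is the β-carbon of the enone O1–C2=C3–C4=O in the 2,3-didehydro form of ring C, and that C2–C1' is the only bond linking two independently substituted halves: an enantioselective rhodium-catalysed 1,4-addition of a ring B arylboronic acid to a preformed 6-prenylchromone forms that bond, sets C2 and leaves O1–C8a in place.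

## Logic of the disconnections

16 to 15. The four O–Si bonds at O5, O7, O2' and O4' are cut. Free phenols would quench the organometallic steps and make the C2–O1 bond labile, and silyl ethers are the one mask that comes off near neutrality. There is no gain in skeleton, but every earlier step becomes compatible. The forward step must release phenols, not phenoxides.

15 to 7 and 14. The C2–C1' bond is cut. This is the only bond whose formation can create C2 while ring C is already closed, so the O1–C8a connectivity, and with it the C6 position of the prenyl group, is never in question. The gain is full convergence: two achiral arenes of similar size, each carrying its own prenyl group. The forward step must deliver the aryl group to one face of the C2=C3 bond, must prefer the enone to two prenyl alkenes, and must not open ring C at the enolate stage.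

7 to 6 to 5. First the O5–Si bond is cut, then the C=C bond of the C6 side chain (isopropylidene exchanged for methylidene). A terminal allyl group can be placed by a sigmatropic shift, a prenyl group cannot be placed directly at C6 this way. The forward metathesis must touch only the terminal alkene and not the C2=C3 bond of the chromone.

5 to 3 (through 4). The C6–CH2 bond is cut and traced back by a [3,3] shift to an O5–CH2 bond. The only free ortho position of O5 is C6, the other being the ring-fusion carbon C4a, so the position of the oxygen dictates the position of the carbon. This is the disconnection that fixes the substituent at C6 and not at C8. The forward step needs heat but no reagent, and the chromone must tolerate it.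

3 to 2 to 1. The O5–CH2 bond and the O7–Si bond are cut. The two hydroxyls of 1 differ sharply in acidity and chelation, so they can be addressed one after the other without a separation problem. The forward alkylation of the chelated 5-OH must be neutral enough to keep the 7-silyl ether.

14 to 11 to 9 to 8. The C1'–B bond, then the C5'–CH2 bond, then two O–Si bonds are cut. The two bromines of 8 sit on exactly the two carbons that must carry boron and prenyl and are equivalent by symmetry, so the first exchange gives one product and no regiochemical question arises. The forward steps pass through aryllithiums ortho to silyloxy groups, which must be trapped before the silyl group migrates from oxygen to carbon; this is why the bulky triisopropylsilyl group is used on ring B.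

## Other disconnections considered

Alternative 1: the O1–C2 bond is cut, which leads to chalcone A1 (from a Claisen–Schmidt condensation). The forward key step would be an intramolecular oxa-Michael addition under a chiral base or thiourea catalyst. This is the route that comes to mind first. Its weakness is structural: A1 has two phenols ortho to the acyl group, one of them next to the prenyl group, and closure through either is comparably easy, so the target skeleton would be accompanied by the 8-prenyl regioisomer A2. The closure is also reversible under the conditions that effect it, so any kinetic enantioselectivity would erode and the regioisomers would equilibrate. Simple 2'-hydroxychalcones without an extra activating group are in addition poor substrates for catalytic asymmetric oxa-Michael reactions. The chosen plan never has an open chain or a free ortho phenol.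

Alternative 2: the C2–H and C3–H bonds are cut, which leads to flavone A3. The forward key step would be an enantioface-selective reduction of the C2=C3 bond, by asymmetric hydrogenation or a copper hydride 1,4-reduction. C2=C3 of A3 is a hindered β-aryl-β-aryloxy enone and a poor hydride acceptor. Hydrogenation catalysts active enough to reduce it would be expected to saturate the two prenyl alkenes or to reduce the C4 carbonyl as well, which would cost a re-oxidation. The usual acidic cyclodehydration that makes flavones also endangers the prenyl/phenol pairs. The chosen plan sets C2 by C–C bond formation and needs no redox step.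

Alternative 3: the C4a–C5 bond of ring A is cut, as in the biosynthesis, which leads to the prenylated tetraketide pyrone A4. The forward key step would be a base-induced opening of the pyrone and Claisen condensation of the chain methylene onto the terminal ester, folding the chain into the acylphloroglucinol ring. The fold would give chalcone A1, so it inherits both problems of alternative 1 (two ortho phenols, reversible closure) and does not address C2 at all. The aldol folding mode competes with the Claisen mode, and the enone in the chain of A4 is exposed to Michael addition during chain assembly. The step count would exceed that of the chosen plan without settling the stereocentre.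

Key step: step 9

Assumption: the rhodium–diene complex is taken to select the faces of the chromone C2=C3 bond in the same sense as those of 2-cyclohexenone, so the (S,S) ligand is specified for the 2S centre; the (R,R) ligand would be used if the sense proved opposite.

## Steps

Step 1
Reactants: 1 5,7-dihydroxy-4H-chromen-4-one
Product: 2 5-hydroxy-7-[(triisopropylsilyl)oxy]-4H-chromen-4-one
Conditions: TIPSCl (1.05 equiv), imidazole, DMF, 0 °C to rt
Reagents that add atoms: triisopropylsilyl chloride, CC(C)[Si](Cl)(C(C)C)C(C)C
Why: Chemoselective silylation: the 7-OH is a free, acidic vinylogous carboxylic acid OH, whereas the 5-OH is locked in a hydrogen bond to the C4 carbonyl and should stay untouched under imidazole conditions.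

Step 2
Reactants: 2 5-hydroxy-7-[(triisopropylsilyl)oxy]-4H-chromen-4-one
Product: 3 5-(allyloxy)-7-[(triisopropylsilyl)oxy]-4H-chromen-4-one
Conditions: allyl alcohol, PPh3, DIAD, THF, 0 °C to rt
Reagents that add atoms: allyl alcohol, C=CCO
Why: Mitsunobu etherification: the chelated 5-OH is acidic enough to protonate the betaine and is alkylated by the allyloxyphosphonium ion under neutral conditions that spare the 7-silyl ether, which a carbonate-mediated alkylation in DMF would endanger.

Step 3
Reactants: 3 5-(allyloxy)-7-[(triisopropylsilyl)oxy]-4H-chromen-4-one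
Product: 5 6-allyl-5-hydroxy-7-[(triisopropylsilyl)oxy]-4H-chromen-4-one, via Claisen dienone 4 (not isolated)
Conditions: PhNEt2, 190 °C, sealed tube
Reagents that add atoms: none
Why: Aromatic Claisen rearrangement: the [3,3] shift can deliver the allyl group from O5 only to C6, because the other ortho position, C4a, is the ring-fusion carbon; dienone 4 then enolises to the chelated phenol 5, which makes the sequence irreversible.

Step 4
Reactants: 5 6-allyl-5-hydroxy-7-[(triisopropylsilyl)oxy]-4H-chromen-4-one
Product: 6 5-hydroxy-6-(3-methylbut-2-en-1-yl)-7-[(triisopropylsilyl)oxy]-4H-chromen-4-one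
Conditions: second-generation Grubbs catalyst (5 mol %), 2-methyl-2-butene (excess), CH2Cl2, 40 °C
Reagents that add atoms: 2-methyl-2-butene, CC=C(C)C
Why: Olefin cross-metathesis: the terminal allyl alkene is the only alkene of 5 that should engage the ruthenium carbene, the chromone C2=C3 bond being an electron-poor, ring-bound vinylogous ester; excess 2-methyl-2-butene transfers the isopropylidene group and gives the trisubstituted prenyl alkene, which does not react further.

Step 5
Reactants: 6 5-hydroxy-6-(3-methylbut-2-en-1-yl)-7-[(triisopropylsilyl)oxy]-4H-chromen-4-one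
Product: 7 5-[(tert-butyldimethylsilyl)oxy]-6-(3-methylbut-2-en-1-yl)-7-[(triisopropylsilyl)oxy]-4H-chromen-4-one
Conditions: TBSOTf, 2,6-lutidine, CH2Cl2, 0 °C to rt
Reagents that add atoms: tert-butyldimethylsilyl triflate, CC(C)(C)[Si](C)(C)OS(=O)(=O)C(F)(F)F
Why: Silylation with a silyl triflate, needed because the 5-OH is chelated and flanked by the prenyl group; 2,6-lutidine scavenges triflic acid so that the prenyl/phenol pair is not cyclised, and masking the 5-OH removes the acidic, chelating site before the rhodium step.

Step 6
Reactants: 8 4,6-dibromobenzene-1,3-diol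
Product: 9 1,5-dibromo-2,4-bis[(triisopropylsilyl)oxy]benzene
Conditions: TIPSCl (2.4 equiv), imidazole, DMF, rt
Reagents that add atoms: triisopropylsilyl chloride, CC(C)[Si](Cl)(C(C)C)C(C)C
Why: Standard silylation of both phenols; triisopropylsilyl is chosen over smaller silyl groups because it resists O-to-C migration in the ortho-lithiated intermediates of steps 7 and 8.

Step 7
Reactants: 9 1,5-dibromo-2,4-bis[(triisopropylsilyl)oxy]benzene
Product: 11 1-bromo-5-(3-methylbut-2-en-1-yl)-2,4-bis[(triisopropylsilyl)oxy]benzene, via bromoaryllithium 10 (not isolated)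
Conditions: n-BuLi (1.05 equiv), THF, −78 °C; then CuBr·SMe2 (10 mol %), prenyl bromide, −78 to 0 °C
Reagents that add atoms: prenyl bromide (1-bromo-3-methylbut-2-ene), CC(C)=CCBr
Why: Bromine–lithium exchange followed by copper-assisted SN2 allylation; the two bromines of 9 are equivalent and the first aryllithium deactivates the ring towards a second exchange, so one prenyl group should enter, at the unsubstituted carbon of the allylic bromide.

Step 8
Reactants: 11 1-bromo-5-(3-methylbut-2-en-1-yl)-2,4-bis[(triisopropylsilyl)oxy]benzene
Product: 14 {5-(3-methylbut-2-en-1-yl)-2,4-bis[(triisopropylsilyl)oxy]phenyl}boronic acid, via prenylated aryllithium 12 (not isolated), via lithium aryltrimethoxyborate 13 (not isolated)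
Conditions: n-BuLi (1.1 equiv), THF, −78 °C; B(OMe)3, −78 °C to rt; then 1 M HCl, 0 °C, short contact
Reagents that add atoms: trimethyl borate, COB(OC)OC; water, O
Why: Bromine–lithium exchange and borylation with a trialkyl borate; brief cold dilute acid hydrolyses the ate complex 13 to the boronic acid and should be too mild for protodeboronation, silyl loss or attack on the prenyl alkene.

Step 9
Reactants: 7 5-[(tert-butyldimethylsilyl)oxy]-6-(3-methylbut-2-en-1-yl)-7-[(triisopropylsilyl)oxy]-4H-chromen-4-one; 14 {5-(3-methylbut-2-en-1-yl)-2,4-bis[(triisopropylsilyl)oxy]phenyl}boronic acid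
Product: 15 (2S)-5-[(tert-butyldimethylsilyl)oxy]-6-(3-methylbut-2-en-1-yl)-2-{5-(3-methylbut-2-en-1-yl)-2,4-bis[(triisopropylsilyl)oxy]phenyl}-7-[(triisopropylsilyl)oxy]-2,3-dihydro-4H-chromen-4-one
Conditions: [RhCl(C2H4)2]2 (2.5 mol %), (S,S)-Ph-bod* [(1S,4S)-2,5-diphenylbicyclo[2.2.2]octa-2,5-diene] (5.5 mol %), K3PO4 (0.2 equiv), 14 (2.5 equiv), 1,4-dioxane/H2O 10:1, 40 °C
Reagents that add atoms: none
Why: This is a rhodium-catalysed enantioselective 1,4-addition of an arylboronic acid to a chromone (Hayashi–Miyaura reaction), a reaction type known on this substrate class. Transmetallation of 14 to the hydroxorhodium–diene complex gives an aryl–rhodium species of monovalent rhodium, which binds the C2=C3 bond of 7 and inserts it with the aryl group going to C2 and rhodium to C3; the resulting oxa-π-allyl rhodium enolate is protonated by water at C3, which releases 15 and regenerates the Rh–OH catalyst. No ring is closed: ring C is already present in 7, so the O1–C8a connectivity and with it the C6 position of the prenyl group cannot change. The single new stereocentre C2 is set under catalyst control in the enantio-determining insertion: the C2-symmetric diene blocks one face of the coordinated enone, and the (S,S) ligand, which delivers aryl groups to 2-cyclohexenone to give (S)-3-arylcyclohexanones, should deliver the aryl group to the corresponding face of the chromone, which with the priorities O1 > C1' > C3 is 2S. The step needs 1,4- over 1,2-selectivity, which the soft aryl–rhodium species and the ortho-substituted aryl group should secure, and chemoselectivity for the enone over the two prenyl alkenes, which are trisubstituted, unactivated and do not insert into aryl–rhodium bonds. The rhodium enolate must be protonated faster than it expels the C8a aryloxide, which the water-rich, weakly basic medium and the fully silylated phenols favour. Protodeboronation of the electron-rich 14 is offset by using it in excess.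

Step 10
Reactants: 15 (2S)-5-[(tert-butyldimethylsilyl)oxy]-6-(3-methylbut-2-en-1-yl)-2-{5-(3-methylbut-2-en-1-yl)-2,4-bis[(triisopropylsilyl)oxy]phenyl}-7-[(triisopropylsilyl)oxy]-2,3-dihydro-4H-chromen-4-one
Product: 16 (2S)-2-[2,4-dihydroxy-5-(3-methylbut-2-en-1-yl)phenyl]-5,7-dihydroxy-6-(3-methylbut-2-en-1-yl)-2,3-dihydro-4H-chromen-4-one
Conditions: TBAF/AcOH 1:1 (6 equiv each), THF, 0 °C to rt
Reagents that add atoms: none
Why: Fluoride-mediated cleavage of the four aryl silyl ethers; acetic acid buffers the medium so that each phenol is protonated as it is released and no phenoxide persists to trigger retro-oxa-Michael opening, hence C2 should keep its S configuration, and the prenyl groups are inert to fluoride.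

## Compound list

1 | 5,7-dihydroxy-4H-chromen-4-one | O=c1ccoc2cc(O)cc(O)c12 | starting material
2 | 5-hydroxy-7-[(triisopropylsilyl)oxy]-4H-chromen-4-one | O=c1ccoc2cc(O[Si](C(C)C)(C(C)C)C(C)C)cc(O)c12 | intermediate
3 | 5-(allyloxy)-7-[(triisopropylsilyl)oxy]-4H-chromen-4-one | C=CCOc1cc(O[Si](C(C)C)(C(C)C)C(C)C)cc2occc(=O)c12 | intermediate
4 | 6-allyl-7-[(triisopropylsilyl)oxy]-4H-chromene-4,5(6H)-dione (Claisen dienone, racemic at C6, not isolated) | C=CCC1C(=O)C2=C(OC=CC2=O)C=C1O[Si](C(C)C)(C(C)C)C(C)C | intermediate
5 | 6-allyl-5-hydroxy-7-[(triisopropylsilyl)oxy]-4H-chromen-4-one | C=CCc1c(O[Si](C(C)C)(C(C)C)C(C)C)cc2occc(=O)c2c1O | intermediate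
6 | 5-hydroxy-6-(3-methylbut-2-en-1-yl)-7-[(triisopropylsilyl)oxy]-4H-chromen-4-one | CC(C)=CCc1c(O[Si](C(C)C)(C(C)C)C(C)C)cc2occc(=O)c2c1O | intermediate
7 | 5-[(tert-butyldimethylsilyl)oxy]-6-(3-methylbut-2-en-1-yl)-7-[(triisopropylsilyl)oxy]-4H-chromen-4-one | CC(C)=CCc1c(O[Si](C(C)C)(C(C)C)C(C)C)cc2occc(=O)c2c1O[Si](C)(C)C(C)(C)C | intermediate
8 | 4,6-dibromobenzene-1,3-diol | Oc1cc(O)c(Br)cc1Br | starting material
9 | 1,5-dibromo-2,4-bis[(triisopropylsilyl)oxy]benzene | CC(C)[Si](Oc1cc(O[Si](C(C)C)(C(C)C)C(C)C)c(Br)cc1Br)(C(C)C)C(C)C | intermediate
10 | {5-bromo-2,4-bis[(triisopropylsilyl)oxy]phenyl}lithium (not isolated) | [Li]c1cc(Br)c(O[Si](C(C)C)(C(C)C)C(C)C)cc1O[Si](C(C)C)(C(C)C)C(C)C | intermediate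
11 | 1-bromo-5-(3-methylbut-2-en-1-yl)-2,4-bis[(triisopropylsilyl)oxy]benzene | CC(C)=CCc1cc(Br)c(O[Si](C(C)C)(C(C)C)C(C)C)cc1O[Si](C(C)C)(C(C)C)C(C)C | intermediate
12 | {5-(3-methylbut-2-en-1-yl)-2,4-bis[(triisopropylsilyl)oxy]phenyl}lithium (not isolated) | [Li]c1cc(CC=C(C)C)c(O[Si](C(C)C)(C(C)C)C(C)C)cc1O[Si](C(C)C)(C(C)C)C(C)C | intermediate
13 | lithium trimethoxy{5-(3-methylbut-2-en-1-yl)-2,4-bis[(triisopropylsilyl)oxy]phenyl}borate (not isolated) | [Li+].CO[B-](OC)(OC)c1cc(CC=C(C)C)c(O[Si](C(C)C)(C(C)C)C(C)C)cc1O[Si](C(C)C)(C(C)C)C(C)C | intermediate
14 | {5-(3-methylbut-2-en-1-yl)-2,4-bis[(triisopropylsilyl)oxy]phenyl}boronic acid | OB(O)c1cc(CC=C(C)C)c(O[Si](C(C)C)(C(C)C)C(C)C)cc1O[Si](C(C)C)(C(C)C)C(C)C | intermediate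
15 | (2S)-5-[(tert-butyldimethylsilyl)oxy]-6-(3-methylbut-2-en-1-yl)-2-{5-(3-methylbut-2-en-1-yl)-2,4-bis[(triisopropylsilyl)oxy]phenyl}-7-[(triisopropylsilyl)oxy]-2,3-dihydro-4H-chromen-4-one | CC(C)=CCc1cc([C@@H]2CC(=O)c3c(cc(O[Si](C(C)C)(C(C)C)C(C)C)c(CC=C(C)C)c3O[Si](C)(C)C(C)(C)C)O2)c(O[Si](C(C)C)(C(C)C)C(C)C)cc1O[Si](C(C)C)(C(C)C)C(C)C | intermediate
16 | (2S)-2-[2,4-dihydroxy-5-(3-methylbut-2-en-1-yl)phenyl]-5,7-dihydroxy-6-(3-methylbut-2-en-1-yl)-2,3-dihydro-4H-chromen-4-one | CC(C)=CCc1cc([C@@H]2CC(=O)c3c(cc(O)c(CC=C(C)C)c3O)O2)c(O)cc1O | target

## Step count and least certain steps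

Total step count: 10 (steps 1–5 for the chromone half, steps 6–8 for the boronic acid half, steps 9 and 10 after convergence).
Longest linear sequence: 7 steps (1, 2, 3, 4, 5, 9, 10) from compound 1.

Step 9 (key step). The most likely failure is slow carbometallation, because both partners are hindered (a silyloxy group ortho to boron in 14, a silyloxy group next to the carbonyl in 7), so that protodeboronation of the electron-rich boronic acid outruns the addition. A second failure mode is expulsion of the C8a aryloxide from the rhodium enolate, which opens ring C and on reclosure would return material of low enantiomeric purity. Fallback: it sets out from 12 (made from 11 as in step 8) and 7. Transmetallation of 12 with MgBr2·OEt2 should give {5-(3-methylbut-2-en-1-yl)-2,4-bis[(triisopropylsilyl)oxy]phenyl}magnesium bromide F1, a harder and more reactive aryl donor. Its conjugate addition to 7, catalysed by CuBr·SMe2 in the presence of Me3SiCl in THF at −78 °C, should give the 4-(trimethylsilyloxy)-2H-chromene silyl enol ether F2. Mild aqueous acid should hydrolyse it to the racemic protected flavanone F3. Preparative chromatography on a chiral stationary phase would then separate 15 from the (2R)-enantiomer F4, and the route is rejoined at 15.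

Step 3. The most likely failure is an onward Cope shift of the dienone 4 from C6 to C8 before it enolises, or thermal degradation of the chromone at 190 °C; either would erode regiochemical purity or material. Fallback: it sets out from 2 and replaces the O-to-C transfer by a halogenation and cross-coupling. Iodination ortho to the free, chelated 5-OH with benzyltrimethylammonium dichloroiodate and CaCO3 in CH2Cl2/MeOH should give 5-hydroxy-6-iodo-7-[(triisopropylsilyl)oxy]-4H-chromen-4-one F5. Stille coupling with tributyl(3-methylbut-2-en-1-yl)stannane and Pd(PPh3)4 in DMF would then install the prenyl group directly, and the route is rejoined at 6.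

Step 7. The most likely failure is attack of the aryl nucleophile at the substituted terminus of prenyl bromide (SN2' course), which would place a 1,1-dimethylallyl group on the ring; silyl migration from oxygen to carbon in 10 on warming is a lesser risk. Fallback: it sets out from 10 and uses an electrophile whose two termini are equivalent. Quenching with allyl bromide should give 1-allyl-5-bromo-2,4-bis[(triisopropylsilyl)oxy]benzene F6, and cross-metathesis with 2-methyl-2-butene under the second-generation Grubbs catalyst would convert the allyl into the prenyl group; the route is rejoined at 11.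

Step 10. The most likely failure is that phenoxides formed by fluoride at O5, O2' or O4' open ring C by retro-oxa-Michael reaction before they are protonated, with erosion of configuration at C2 and migration of the prenyl group between C6 and C8; slow cleavage of the hindered triisopropylsilyl ethers would lengthen the exposure. Fallback: it sets out from 15 and never lets a phenoxide persist. Treatment with CsF and Ac2O in DMF should trap each phenoxide as it forms and give the (2S)-tetraacetate F7, a neutral compound that could also be recrystallised. Ammonium acetate in aqueous methanol at rt, a neutral deacetylation, should then release the four phenols, and the route is rejoined at 16.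

## Further compounds

F1 | step 9 | {5-(3-methylbut-2-en-1-yl)-2,4-bis[(triisopropylsilyl)oxy]phenyl}magnesium bromide | Br[Mg]c1cc(CC=C(C)C)c(O[Si](C(C)C)(C(C)C)C(C)C)cc1O[Si](C(C)C)(C(C)C)C(C)C
F2 | step 9 | racemic 5-[(tert-butyldimethylsilyl)oxy]-6-(3-methylbut-2-en-1-yl)-2-{5-(3-methylbut-2-en-1-yl)-2,4-bis[(triisopropylsilyl)oxy]phenyl}-7-[(triisopropylsilyl)oxy]-4-[(trimethylsilyl)oxy]-2H-chromene | CC(C)=CCc1cc(C2C=C(O[Si](C)(C)C)c3c(cc(O[Si](C(C)C)(C(C)C)C(C)C)c(CC=C(C)C)c3O[Si](C)(C)C(C)(C)C)O2)c(O[Si](C(C)C)(C(C)C)C(C)C)cc1O[Si](C(C)C)(C(C)C)C(C)C
F3 | step 9 | racemic 5-[(tert-butyldimethylsilyl)oxy]-6-(3-methylbut-2-en-1-yl)-2-{5-(3-methylbut-2-en-1-yl)-2,4-bis[(triisopropylsilyl)oxy]phenyl}-7-[(triisopropylsilyl)oxy]-2,3-dihydro-4H-chromen-4-one | CC(C)=CCc1cc(C2CC(=O)c3c(cc(O[Si](C(C)C)(C(C)C)C(C)C)c(CC=C(C)C)c3O[Si](C)(C)C(C)(C)C)O2)c(O[Si](C(C)C)(C(C)C)C(C)C)cc1O[Si](C(C)C)(C(C)C)C(C)C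
F4 | step 9 | (2R)-5-[(tert-butyldimethylsilyl)oxy]-6-(3-methylbut-2-en-1-yl)-2-{5-(3-methylbut-2-en-1-yl)-2,4-bis[(triisopropylsilyl)oxy]phenyl}-7-[(triisopropylsilyl)oxy]-2,3-dihydro-4H-chromen-4-one | CC(C)=CCc1cc([C@H]2CC(=O)c3c(cc(O[Si](C(C)C)(C(C)C)C(C)C)c(CC=C(C)C)c3O[Si](C)(C)C(C)(C)C)O2)c(O[Si](C(C)C)(C(C)C)C(C)C)cc1O[Si](C(C)C)(C(C)C)C(C)C
F5 | step 3 | 5-hydroxy-6-iodo-7-[(triisopropylsilyl)oxy]-4H-chromen-4-one | O=c1ccoc2cc(O[Si](C(C)C)(C(C)C)C(C)C)c(I)c(O)c12
F6 | step 7 | 1-allyl-5-bromo-2,4-bis[(triisopropylsilyl)oxy]benzene | C=CCc1cc(Br)c(O[Si](C(C)C)(C(C)C)C(C)C)cc1O[Si](C(C)C)(C(C)C)C(C)C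
F7 | step 10 | (2S)-2-[2,4-diacetoxy-5-(3-methylbut-2-en-1-yl)phenyl]-6-(3-methylbut-2-en-1-yl)-4-oxo-3,4-dihydro-2H-chromene-5,7-diyl diacetate | CC(C)=CCc1cc([C@@H]2CC(=O)c3c(cc(OC(C)=O)c(CC=C(C)C)c3OC(C)=O)O2)c(OC(C)=O)cc1OC(C)=O
A1 | alternative 1 | (E)-3-[2,4-dihydroxy-5-(3-methylbut-2-en-1-yl)phenyl]-1-[2,4,6-trihydroxy-3-(3-methylbut-2-en-1-yl)phenyl]prop-2-en-1-one | CC(C)=CCc1cc(/C=C/C(=O)c2c(O)cc(O)c(CC=C(C)C)c2O)c(O)cc1O
A2 | alternative 1 | 2-[2,4-dihydroxy-5-(3-methylbut-2-en-1-yl)phenyl]-5,7-dihydroxy-8-(3-methylbut-2-en-1-yl)-2,3-dihydro-4H-chromen-4-one (configuration at C2 not controlled) | CC(C)=CCc1cc(C2CC(=O)c3c(O)cc(O)c(CC=C(C)C)c3O2)c(O)cc1O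
A3 | alternative 2 | 2-[2,4-dihydroxy-5-(3-methylbut-2-en-1-yl)phenyl]-5,7-dihydroxy-6-(3-methylbut-2-en-1-yl)-4H-chromen-4-one | CC(C)=CCc1cc(-c2cc(=O)c3c(O)c(CC=C(C)C)c(O)cc3o2)c(O)cc1O
A4 | alternative 3 | 6-{(E)-4-[2,4-dihydroxy-5-(3-methylbut-2-en-1-yl)phenyl]-2-oxobut-3-en-1-yl}-4-hydroxy-3-(3-methylbut-2-en-1-yl)-2H-pyran-2-one | CC(C)=CCc1cc(/C=C/C(=O)Cc2cc(O)c(CC=C(C)C)c(=O)o2)c(O)cc1O
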